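The earlier runs and the new flask are simulated with constants of no real substance; scatter was added.

2.89 is the number to watch when you repeat this flask: it is the selectivity factor s, the rate of the left-handed reaction over the right-handed one at equal substrate amounts, read here as left-handed over right-handed product, pooled over the eta, delta and beta readings at 50.0 min.

common to all: free catalyst 0.2 mol%

| flask | left-handed substrate | right-handed substrate | coupling partner | remark | time |
|---|---|---|---|---|---|
| eta | 0.27 M | 0.27 M | 1 equiv (fed, over 12 min) | run made earlier; the fed solution adds 0.20 times the starting volume |  |
| delta | 0.60 M | 0.60 M | 1 equiv (fed, over 12 min) | run made earlier; the fed solution adds 0.20 times the starting volume |  |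
| beta | 0.40 M | 0.40 M | 0.50 equiv (fed, over 12 min) | run made earlier; the fed solution adds 0.20 times the starting volume |  |
| flask | 0.40 M | 0.40 M | 1.00 equiv (fed, over 12 min) | the fed solution adds 0.20 times the starting volume | 50 min |

- eta (time / min: left-handed product / %, right-handed product / %): 4.00: 0, 0; 10.0: 0, 2; 20.0: 1, 1; 50.0: 7, 1
- delta (time / min: left-handed product / %, right-handed product / %): 4.00: 2, 0; 10.0: 3, 1; 20.0: 4, 1; 50.0: 15, 4
- beta (time / min: left-handed product / %, right-handed product / %): 4.00: 1, 0; 10.0: 1, 2; 20.0: 1, 0; 50.0: 4, 4

(standard deviation of a reading: 1.5 percentage points)

- free catalyst is single-handed; left-handed substrate and right-handed substrate are mirror images of each other, charged as a racemate, each of them at the stated concentration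
- charges are per starting volume, the dose included; the dosed solution carries all of it
- an excess is below zero if the other one leads

* excess of left-handed product over right-handed product in the product at 1.0 min
* excess of left-handed product over right-handed product in the product at 50 min
* part of the left-handed substrate and right-handed substrate charged together that has reacted at 50 min

With readings scattering by 1.5 percentage points, s is a rough reading. In the delta run, the readings at 50.0 min put 30.0% of the left-handed substrate's charge against 8.00% of the right-handed substrate's charge in product, so the two substrates no longer stand at nearly equal amounts there, and that makes s rougher still. For the flask at 1.0 min I freeze both substrates at their equal charges. The product ratio then stays at s, and the excess is s minus one over s plus one. My reckoning gives 48.6% for the early excess in the flask, less than the forecast's figure.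

The forecast says 50% at 1.0 min, 47% at 50 min ("Slight depletion gives about 47% at 50 min") and 13% reacted.

The flask gives 51.5%, 49.5% and 9.88%, so all three forecasts hold within their margins.

    coupling partner + free catalyst + left-handed substrate → free catalyst + left-handed product (k = 0.428 L² mol⁻² s⁻¹)
    coupling partner + free catalyst + right-handed substrate → free catalyst + right-handed product (k = 0.137 L² mol⁻² s⁻¹)
    coupling partner + free catalyst → spent catalyst A (k = 6.53 × 10⁻⁵ L mol⁻¹ s⁻¹)
    free catalyst → spent catalyst B (k = 8.69 × 10⁻⁵ s⁻¹)
    coupling partner ⇌ dormant form (K = 15.0, k = 1.51 × 10⁻⁴ s⁻¹)

In the flask at 50 min, 85% of the left-handed substrate and 95% of the right-handed substrate are left, and the excess has fallen by 2 points since 1.0 min. Dividing the flask's 7.39% of left-handed product by s = 2.89 gives 2.56% of right-handed product, and the flask holds 2.50%. The neighbour flask has a quarter of the catalyst, 0.05 mol%, and 2.84% reacted. There the same division of 2.14% gives 0.740%, against 0.696% found.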